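Time is what a slow addition stretches, so I asked how long reagent lasts while it waits 10 min for its partner.

| flask | starting material | reagent | catalyst | temperature | remark | time |
|---|---|---|---|---|---|---|
| north-west | 13 mM | 1 equiv | 8 mol% | 20 °C | run made earlier |  |
| south | 13 mM | 1 equiv | 4 mol% | 31 °C | run made earlier |  |
| south-east | 13 mM | 1 equiv | 6 mol% | 20 °C | run made earlier |  |
| north | 20 mM | 1 equiv | 8 mol% | 31 °C | run made earlier |  |
| summer | 13 mM (fed, over 10 min) | 1.00 equiv | 8 mol% | 25 °C | all else is in the flask from the start; the feed brings no volume worth counting | 12 min |
| dawn | 13 mM (fed, over 10 min) | 1.00 equiv | 8 mol% |  | the addition at −5 °C, then warmed to 25 °C; the feed brings no volume worth counting | 12 min |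
| autumn | 13 mM | 1.00 equiv (fed, over 10 min) | 8 mol% | 25 °C | all else is in the flask from the start; the feed brings no volume worth counting | 12 min |
| winter | 13 mM | 1.00 equiv | 8 mol% |  | everything together at the start at −5 °C, warmed to 25 °C at 10 min | 12 min |

| run | time / min | target / % |
|---|---|---|
| north-west | 0.833 | 84 |
| north-west | 2.50 | 88 |
| north-west | 4.00 | 86 |
| north-west | 6.00 | 82 |
| north-west | 10.0 | 82 |
| north-west | 12.0 | 82 |
| south | 1.50 | 69 |
| south | 3.00 | 76 |
| south | 5.00 | 79 |
| south | 6.00 | 79 |
| south | 8.00 | 76 |
| south | 10.0 | 80 |
| south-east | 0.833 | 77 |
| south-east | 1.33 | 84 |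
| south-east | 2.00 | 82 |
| south-east | 4.00 | 84 |
| south-east | 6.00 | 83 |
| south-east | 10.0 | 82 |
| north | 2.00 | 85 |
| north | 4.00 | 84 |
| north | 6.00 | 81 |
| north | 8.00 | 80 |
| north | 10.0 | 79 |

(scatter of a reading: 1.5 percentage points)

- the flask with the highest amount of target, in percent of the starting material charged ("all alike" if they lie within 1.5 percentage points) (summer / dawn / autumn / winter / all alike)
- final target, as a percentage of the starting material charged, in summer
- final target, as a percentage of the starting material charged, in dawn
- final target, as a percentage of the starting material charged, in autumn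
- final target, as a percentage of the starting material charged, in winter

The north-west run has summer's charges at 20 °C. For equal charges the integrated second-order rate makes the half-time the reading's time multiplied by unreacted over reacted share, and the first reading gives 0.159 min. I took the shortfall at the peak reading of 88% as reagent lost in a step second order in reagent, which would leave that peak unmoved by concentration, so that 0.136 of loss goes with each target (a selectivity factor). Lone reagent at its full c_reagent then halves in 1.16 min, and the feed lasts 8.59 such half-lives: this is the waiting number N. If fed starting material reacts at once, c_reagent falls by feed and loss together, and the integral reaches zero at the fraction arctan(√N)/√N of the feed, which in its large-N form gives about 42.3% converted in summer. In autumn reagent is fed into a flask that holds the starting material, so I expected that flask and winter near the peak. One number was not enough, though: N ignores the slow decline after the peak, and the runs do not give its value at −5 °C, so I left dawn unreckoned.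

The forecast gave 79% for summer, 82% for dawn, 82% for autumn and 85% for winter, with winter highest, holding that “Feeding starting material exposes target to excess reagent”, and it parts from my summer figure.

The flasks gave 50.5% in summer, 72.4% in dawn, 84.9% in autumn and 92.2% in winter, so winter stood highest. In summer 86% of the homo dimer's turnover up to the asked time lay behind it at 1.20 min. N's 42.3% stands against 55.3% of target and isomer of the product together in summer, with 44.7% of starting material left.

    starting material + reagent + catalyst → target + catalyst, rate k1*[starting material]*[reagent]*[catalyst]/(1 + ([starting material]/sat1)) (14.0 mM, k = 15000 M⁻² s⁻¹, Ea = 17.0 kJ mol⁻¹)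
    reagent ⇌ dormant form (K = 3.00, k = 0.00820 s⁻¹, Ea = 94.0 kJ mol⁻¹, ΔH = −22.0 kJ mol⁻¹)
    target + catalyst ⇌ isomer of the product + catalyst, rate k3*[catalyst]*[target] forward; the back reaction follows from the equilibrium constant (K = 0.420, k = 0.220 M⁻¹ s⁻¹, Ea = 38.0 kJ mol⁻¹, ΔH = −38.0 kJ mol⁻¹)
    2 reagent → homo dimer (k = 0.420 M⁻¹ s⁻¹, Ea = 42.0 kJ mol⁻¹)
    (constants at 25 °C)

For summer's neighbour with 0.250 equiv of reagent, the same N and the arctangent's first two terms give 20.5% converted. The computed neighbour holds 18.2% of target and 1.96% of isomer of the product, with 79.8% of starting material left.

(The readings come from a simulation for an exercise; noise was put on by code.)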